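**Retrosynthetic overview**
1. Feature: the 2,2-dimethylchroman-3-ol ring (O1'–C2'(CH3)2–C3'(OH)–C4'H2, fused to the arene through C8a'–O1' and C4a'–C4') is a phenol oxygen and an ortho benzylic carbon bridged by two carbons. It therefore maps onto an ortho-quinone methide plus the alkene (CH3)2C=CH–Si, with C3'–OH traced back to C3'–Si.
2. Key disconnection: C4'–C3' and O1'–C2', by inverse-demand oxa-Diels–Alder reaction of the quinone methide from the C5-[4-hydroxy-3-(hydroxymethyl)benzyl]butenolide with (2-methylprop-1-enyl)diphenylsilanol under a chiral Brønsted acid. A silanol is chosen because it can hydrogen-bond to the catalyst and is oxidised by buffered H2O2 without prior unmasking.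
3. C5–CH2Ar (butenolide numbering O1, C2=O, C3–OCH3, C4–aryl, C5): asymmetric phase-transfer benzylation of the C5–H butenolide ester with the acetonide-masked salicyl-type benzyl bromide sets the quaternary centre.
4. Butenolide ring (C4–C5 and O1–C2): aldol–lactonisation of methyl 3,4-bis(benzyloxy)phenylpyruvate with methyl glyoxylate, then O-methylation.
5. Ring order: butenolide (step 4), temporary benzodioxine (step 7, opened in step 11), dihydropyran (step 13). The end game is Tamao oxidation with retention, then hydrogenolysis.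

Key step: step 13

Assumption: no close precedent fixes the sense of induction in the two catalyst-controlled steps (10 and 13), so the catalyst antipode written for step 10 is a working choice and the equally available mirror-image catalyst is taken if a test run shows the opposite sense. For step 13 both catalyst antipodes are available, and the one that leads to 23 is assigned by a test run.

**Step 1**
Reactants: 1 3,4-bis(benzyloxy)benzaldehyde; 2 hydantoin
Product: 3 (Z)-5-[3,4-bis(benzyloxy)benzylidene]imidazolidine-2,4-dione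
Conditions: NH4OAc, AcOH, reflux
Reagents that add atoms: none
Why: Knoevenagel condensation of the acidic CH2 of hydantoin with a non-enolisable aromatic aldehyde should give the conjugated, poorly soluble (Z)-arylidene compound, which can be collected by filtration.

**Step 2**
Reactants: 3 (Z)-5-[3,4-bis(benzyloxy)benzylidene]imidazolidine-2,4-dione
Product: 4 3-[3,4-bis(benzyloxy)phenyl]-2-oxopropanoic acid
Conditions: 20% aq NaOH, reflux, N2; then 6 M HCl, 0 °C
Reagents that add atoms: water, O
Why: Alkaline hydrolysis of a 5-arylidenehydantoin (ring opening, then enamide hydrolysis) is the classical route to arylpyruvic acids, and benzyl aryl ethers are inert to hot alkali.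

**Step 3**
Reactants: 4 3-[3,4-bis(benzyloxy)phenyl]-2-oxopropanoic acid
Product: 5 methyl 3-[3,4-bis(benzyloxy)phenyl]-2-oxopropanoate
Conditions: MeI, KHCO3, DMF, rt
Reagents that add atoms: iodomethane, CI
Why: Carboxylate alkylation (SN2) under bicarbonate, a base too weak to deprotonate the enol or the benzylic carbon, should esterify only the acid.

**Step 4**
Reactants: 5 methyl 3-[3,4-bis(benzyloxy)phenyl]-2-oxopropanoate; 6 methyl 2-hydroxy-2-methoxyacetate
Product: 9 methyl (±)-3-[3,4-bis(benzyloxy)phenyl]-4-hydroxy-5-oxo-2,5-dihydrofuran-2-carboxylate, via methyl glyoxylate 7 (not isolated), via aldol adduct 8 (not isolated)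
Conditions: 6 (2 equiv), Et3N (1.2 equiv), THF, 0 °C → rt, Ar; 1 M HCl work-up
Reagents that add atoms: none
Why: In this cross aldol–lactonisation (isotetronic acid synthesis) the amine enolises 5 at its benzylic carbon, the non-enolisable and far more electrophilic aldehyde 7 outcompetes self-condensation of 5, and the alkoxide of 8 closes 5-exo-trig on the keto-ester carbonyl to give the enolised butenolide as a racemate whose C5 centre is erased in step 10.

**Step 5**
Reactants: 9 methyl (±)-3-[3,4-bis(benzyloxy)phenyl]-4-hydroxy-5-oxo-2,5-dihydrofuran-2-carboxylate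
Product: 10 methyl (±)-3-[3,4-bis(benzyloxy)phenyl]-4-methoxy-5-oxo-2,5-dihydrofuran-2-carboxylate
Conditions: TMSCHN2, toluene–MeOH (4:1), 0 °C
Reagents that add atoms: (trimethylsilyl)diazomethane, C[Si](C)(C)C=[N+]=[N-]
Why: The acidic enol OH of the isotetronic acid is methylated by the diazoalkane without added base, which avoids C-methylation at the acidic C5–H.

**Step 6**
Reactants: 11 methyl 3-formyl-4-hydroxybenzoate
Product: 12 methyl 4-hydroxy-3-(hydroxymethyl)benzoate
Conditions: NaBH4, MeOH, 0 °C
Reagents that add atoms: none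
Why: Borohydride reduction is chemoselective for the aldehyde and leaves the aromatic ester untouched.

**Step 7**
Reactants: 12 methyl 4-hydroxy-3-(hydroxymethyl)benzoate
Product: 13 methyl 2,2-dimethyl-4H-1,3-benzodioxine-6-carboxylate
Conditions: 2,2-dimethoxypropane, p-TsOH·H2O (cat.), acetone, rt
Reagents that add atoms: 2,2-dimethoxypropane, COC(C)(C)OC
Why: Acid-catalysed transketalisation ties the phenol and the ortho benzylic alcohol into a six-membered ketal, and the para ester suppresses benzylic ionisation while acid is present.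

**Step 8**
Reactants: 13 methyl 2,2-dimethyl-4H-1,3-benzodioxine-6-carboxylate
Product: 14 (2,2-dimethyl-4H-1,3-benzodioxin-6-yl)methanol
Conditions: LiAlH4, THF, 0 °C; then H2O, 15% aq NaOH
Reagents that add atoms: none
Why: Hydride reduction of the ester gives the primary benzylic alcohol, and the ketal is inert to LiAlH4 and to the basic work-up.

**Step 9**
Reactants: 14 (2,2-dimethyl-4H-1,3-benzodioxin-6-yl)methanol
Product: 15 6-(bromomethyl)-2,2-dimethyl-4H-1,3-benzodioxine
Conditions: CBr4, PPh3, CH2Cl2, 0 °C; used at once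
Reagents that add atoms: tetrabromomethane, BrC(Br)(Br)Br
Why: The Appel reaction converts the alcohol into the bromide under neutral conditions that spare the ketal, and the reactive para-alkoxybenzyl bromide is carried on without storage.

**Step 10**
Reactants: 10 methyl (±)-3-[3,4-bis(benzyloxy)phenyl]-4-methoxy-5-oxo-2,5-dihydrofuran-2-carboxylate; 15 6-(bromomethyl)-2,2-dimethyl-4H-1,3-benzodioxine
Product: 16 methyl (2S)-3-[3,4-bis(benzyloxy)phenyl]-2-[(2,2-dimethyl-4H-1,3-benzodioxin-6-yl)methyl]-4-methoxy-5-oxo-2,5-dihydrofuran-2-carboxylate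
Conditions: (S)-4,4-dibutyl-2,6-bis(3,4,5-trifluorophenyl)-4,5-dihydro-3H-dinaphtho[2,1-c:1',2'-e]azepinium bromide (2 mol %), Cs2CO3, toluene, −20 °C, Ar
Reagents that add atoms: none
Why: In this asymmetric phase-transfer alkylation, known for the benzo-fused analogues (phthalide-3-carboxylates), solid carbonate removes the doubly activated C5–H, the planar furanolate pairs with the chiral ammonium ion so that one face is open to the bromide and C5 is set as (S), and C5 should react rather than C3 because charge gathers next to the ester and away from the donor methoxy group.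

**Step 11**
Reactants: 16 methyl (2S)-3-[3,4-bis(benzyloxy)phenyl]-2-[(2,2-dimethyl-4H-1,3-benzodioxin-6-yl)methyl]-4-methoxy-5-oxo-2,5-dihydrofuran-2-carboxylate
Product: 17 methyl (2S)-3-[3,4-bis(benzyloxy)phenyl]-2-[4-hydroxy-3-(hydroxymethyl)benzyl]-4-methoxy-5-oxo-2,5-dihydrofuran-2-carboxylate
Conditions: AcOH–H2O–THF (3:1:1), 40 °C
Reagents that add atoms: none
Why: Mild aqueous acid hydrolyses the aryl alkyl ketal but is too weak to ionise the primary benzylic alcohol or to touch the ester, the lactone or the benzyl ethers.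

**Step 12**
Reactants: 18 2-methylprop-1-enylmagnesium bromide; 19 dichlorodiphenylsilane
Product: 21 (2-methylprop-1-enyl)diphenylsilanol, via chlorosilane 20 (not isolated)
Conditions: 18 added to 19 (1.1 equiv), THF, 0 °C → rt; then sat. aq NaHCO3, Et2O, 0 °C
Reagents that add atoms: water, O
Why: Grignard substitution at silicon should stop after one chloride for steric reasons, bicarbonate hydrolysis of the remaining Si–Cl gives the silanol, and the two phenyl groups protect it from self-condensation to the disiloxane.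

**Step 13**
Reactants: 17 methyl (2S)-3-[3,4-bis(benzyloxy)phenyl]-2-[4-hydroxy-3-(hydroxymethyl)benzyl]-4-methoxy-5-oxo-2,5-dihydrofuran-2-carboxylate; 21 (2-methylprop-1-enyl)diphenylsilanol
Product: 23 methyl (2S)-3-[3,4-bis(benzyloxy)phenyl]-2-{[(3S)-3-(hydroxydiphenylsilyl)-2,2-dimethyl-3,4-dihydro-2H-chromen-6-yl]methyl}-4-methoxy-5-oxo-2,5-dihydrofuran-2-carboxylate, via ortho-quinone methide 22 (not isolated)
Conditions: 3,3'-bis(2,4,6-triisopropylphenyl)-1,1'-binaphthyl-2,2'-diyl N-triflylphosphoramide (10 mol %, whichever enantiomer gives the 3'S product), 21 (5 equiv), 5 Å MS, toluene–CH2Cl2 (3:1), 0 °C → rt, slow addition of 17; Et3N quench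
Reagents that add atoms: none
Why: Proposed new method: protonation of the benzylic hydroxyl of 17 by the N-triflylphosphoramide and loss of water into the sieves should release quinone methide 22 as a hydrogen-bonded, ion-pair-like complex of the catalyst, whose P=O at the same time accepts a hydrogen bond from the Si–OH of 21, so that both partners are held in one chiral pocket. The first bond grows between the exocyclic CH2 of 22 and the CH(Si) terminus of the alkene (C4'–C3'), the resulting cationic character sits on the dimethyl-bearing carbon, and O1' bonds to that carbon (O1'–C2') with return of the proton to the catalyst, so the six-membered dihydropyran ring is closed by an asynchronous inverse-demand oxa-[4+2] cycloaddition (in the stepwise limit, capture of the C2' cation by the phenol oxygen). The closest known reaction types are the chiral phosphoric acid or N-triflylphosphoramide catalysed [4+2] cycloaddition of in situ formed ortho-quinone methides with styrenes, enecarbamates or vinyl sulfides and the achiral strong-acid annulation of ortho-hydroxybenzyl alcohols with simple alkenes, whereas a vinylsilane partner and a quinone methide with an unsubstituted CH2 terminus are untested. C3' is the only new stereocentre and is fixed by which alkene face meets the planar 22, and the controlling element is the catalyst, which grips the silanol two bonds away from C3', because C5 is too remote to bias the approach. Regioselectivity (2,2-dimethyl-3-silyl) comes from the alkene itself, since only attack through CH(Si) places charge on a tertiary carbon next to the C–Si bond, while the needed chemoselectivity, ring closure faster than removal of silicon, is supported by the two phenyl groups that shield silicon, by the non-nucleophilic counter-anion and by the sieves, and slow addition of 17 into excess 21 keeps 22 from self-condensing. The hydroxyl on silicon also prepares step 14, because an aryldimethylsilyl group would need acid, bromine or mercury salts for unmasking, which neither the β-aryloxysilane nor the electron-rich arenes should survive.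

**Step 14**
Reactants: 23 methyl (2S)-3-[3,4-bis(benzyloxy)phenyl]-2-{[(3S)-3-(hydroxydiphenylsilyl)-2,2-dimethyl-3,4-dihydro-2H-chromen-6-yl]methyl}-4-methoxy-5-oxo-2,5-dihydrofuran-2-carboxylate
Product: 24 methyl (2S)-3-[3,4-bis(benzyloxy)phenyl]-2-{[(3S)-3-hydroxy-2,2-dimethyl-3,4-dihydro-2H-chromen-6-yl]methyl}-4-methoxy-5-oxo-2,5-dihydrofuran-2-carboxylate
Conditions: 30% aq H2O2 (excess), KF, KHCO3, THF–MeOH (1:1), 0 °C → rt
Reagents that add atoms: hydrogen peroxide, OO
Why: In the Tamao oxidation, known for silanols and alkoxysilanes including β-oxygenated ones, hydroperoxide adds to the activated silicon and C3' migrates from Si to O with retention, while the bicarbonate buffer, methanol as a degenerate transesterification partner and the benzyl ethers on the catechol protect the rest of the molecule.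

**Step 15**
Reactants: 24 methyl (2S)-3-[3,4-bis(benzyloxy)phenyl]-2-{[(3S)-3-hydroxy-2,2-dimethyl-3,4-dihydro-2H-chromen-6-yl]methyl}-4-methoxy-5-oxo-2,5-dihydrofuran-2-carboxylate
Product: 25 methyl (2S)-3-(3,4-dihydroxyphenyl)-2-{[(3S)-3-hydroxy-2,2-dimethyl-3,4-dihydro-2H-chromen-6-yl]methyl}-4-methoxy-5-oxo-2,5-dihydrofuran-2-carboxylate
Conditions: H2 (1 atm), 10% Pd/C, EtOAc–MeOH, rt
Reagents that add atoms: none
Why: Hydrogenolysis removes both benzyl ethers, and the tetrasubstituted, aryl- and methoxy-bearing butenolide alkene is too hindered to be reduced at atmospheric pressure.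

**Compound list**
1 | 3,4-bis(benzyloxy)benzaldehyde | O=Cc1ccc(OCc2ccccc2)c(OCc2ccccc2)c1 | starting material
2 | hydantoin (imidazolidine-2,4-dione) | O=C1CNC(=O)N1 | starting material
3 | (Z)-5-[3,4-bis(benzyloxy)benzylidene]imidazolidine-2,4-dione | O=C1NC(=O)/C(=C/c2ccc(OCc3ccccc3)c(OCc3ccccc3)c2)N1 | intermediate
4 | 3-[3,4-bis(benzyloxy)phenyl]-2-oxopropanoic acid | OC(=O)C(=O)Cc1ccc(OCc2ccccc2)c(OCc2ccccc2)c1 | intermediate
5 | methyl 3-[3,4-bis(benzyloxy)phenyl]-2-oxopropanoate | COC(=O)C(=O)Cc1ccc(OCc2ccccc2)c(OCc2ccccc2)c1 | intermediate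
6 | methyl 2-hydroxy-2-methoxyacetate (methyl glyoxylate methyl hemiacetal) | COC(O)C(=O)OC | starting material
7 | methyl glyoxylate | COC(=O)C=O | intermediate
8 | dimethyl 3-[3,4-bis(benzyloxy)phenyl]-2-hydroxy-4-oxopentanedioate (aldol adduct, stereoisomer mixture) | COC(=O)C(O)C(c1ccc(OCc2ccccc2)c(OCc2ccccc2)c1)C(=O)C(=O)OC | intermediate
9 | methyl (±)-3-[3,4-bis(benzyloxy)phenyl]-4-hydroxy-5-oxo-2,5-dihydrofuran-2-carboxylate | COC(=O)C1OC(=O)C(O)=C1c1ccc(OCc2ccccc2)c(OCc2ccccc2)c1 | intermediate
10 | methyl (±)-3-[3,4-bis(benzyloxy)phenyl]-4-methoxy-5-oxo-2,5-dihydrofuran-2-carboxylate | COC(=O)C1OC(=O)C(OC)=C1c1ccc(OCc2ccccc2)c(OCc2ccccc2)c1 | intermediate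
11 | methyl 3-formyl-4-hydroxybenzoate | COC(=O)c1ccc(O)c(C=O)c1 | starting material
12 | methyl 4-hydroxy-3-(hydroxymethyl)benzoate | COC(=O)c1ccc(O)c(CO)c1 | intermediate
13 | methyl 2,2-dimethyl-4H-1,3-benzodioxine-6-carboxylate | COC(=O)c1ccc2OC(C)(C)OCc2c1 | intermediate
14 | (2,2-dimethyl-4H-1,3-benzodioxin-6-yl)methanol | OCc1ccc2OC(C)(C)OCc2c1 | intermediate
15 | 6-(bromomethyl)-2,2-dimethyl-4H-1,3-benzodioxine | BrCc1ccc2OC(C)(C)OCc2c1 | intermediate
16 | methyl (2S)-3-[3,4-bis(benzyloxy)phenyl]-2-[(2,2-dimethyl-4H-1,3-benzodioxin-6-yl)methyl]-4-methoxy-5-oxo-2,5-dihydrofuran-2-carboxylate | COC(=O)[C@@]1(Cc2ccc3OC(C)(C)OCc3c2)OC(=O)C(OC)=C1c1ccc(OCc2ccccc2)c(OCc2ccccc2)c1 | intermediate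
17 | methyl (2S)-3-[3,4-bis(benzyloxy)phenyl]-2-[4-hydroxy-3-(hydroxymethyl)benzyl]-4-methoxy-5-oxo-2,5-dihydrofuran-2-carboxylate | COC(=O)[C@@]1(Cc2ccc(O)c(CO)c2)OC(=O)C(OC)=C1c1ccc(OCc2ccccc2)c(OCc2ccccc2)c1 | intermediate
18 | 2-methylprop-1-enylmagnesium bromide (solution in THF) | CC(C)=C[Mg]Br | starting material
19 | dichlorodiphenylsilane | Cl[Si](Cl)(c1ccccc1)c1ccccc1 | starting material
20 | chloro(2-methylprop-1-enyl)diphenylsilane | CC(C)=C[Si](Cl)(c1ccccc1)c1ccccc1 | intermediate
21 | (2-methylprop-1-enyl)diphenylsilanol | CC(C)=C[Si](O)(c1ccccc1)c1ccccc1 | intermediate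
22 | ortho-quinone methide: methyl (2S)-3-[3,4-bis(benzyloxy)phenyl]-4-methoxy-2-[(3-methylidene-4-oxocyclohexa-1,5-dien-1-yl)methyl]-5-oxo-2,5-dihydrofuran-2-carboxylate | COC(=O)[C@@]1(CC2=CC(=C)C(=O)C=C2)OC(=O)C(OC)=C1c1ccc(OCc2ccccc2)c(OCc2ccccc2)c1 | intermediate
23 | methyl (2S)-3-[3,4-bis(benzyloxy)phenyl]-2-{[(3S)-3-(hydroxydiphenylsilyl)-2,2-dimethyl-3,4-dihydro-2H-chromen-6-yl]methyl}-4-methoxy-5-oxo-2,5-dihydrofuran-2-carboxylate | COC(=O)[C@@]1(Cc2ccc3c(c2)C[C@H]([Si](O)(c4ccccc4)c4ccccc4)C(C)(C)O3)OC(=O)C(OC)=C1c1ccc(OCc2ccccc2)c(OCc2ccccc2)c1 | intermediate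
24 | methyl (2S)-3-[3,4-bis(benzyloxy)phenyl]-2-{[(3S)-3-hydroxy-2,2-dimethyl-3,4-dihydro-2H-chromen-6-yl]methyl}-4-methoxy-5-oxo-2,5-dihydrofuran-2-carboxylate | COC(=O)[C@@]1(Cc2ccc3c(c2)C[C@H](O)C(C)(C)O3)OC(=O)C(OC)=C1c1ccc(OCc2ccccc2)c(OCc2ccccc2)c1 | intermediate
25 | methyl (2S)-3-(3,4-dihydroxyphenyl)-2-{[(3S)-3-hydroxy-2,2-dimethyl-3,4-dihydro-2H-chromen-6-yl]methyl}-4-methoxy-5-oxo-2,5-dihydrofuran-2-carboxylate (CNP0289675.4) | COC(=O)[C@@]1(Cc2ccc3c(c2)C[C@H](O)C(C)(C)O3)OC(=O)C(OC)=C1c1ccc(O)c(O)c1 | target

**Step count**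
Total step count: 15.
Longest linear sequence: 10 steps (1–5, 10, 11, 13, 14, 15).

**Steps most likely to fail**

1. Step 13.
 - What may go wrong:
   - Sluggish ionisation of the primary benzylic alcohol, followed by self-condensation of the quinone methide.
   - Nucleophilic removal of silicon from the β-silyl cation, or acid-induced re-opening of the product ring.
   - 1,2-Silyl migration with five-membered ring closure.
   - Weak discrimination of the two alkene faces, which would give C3' epimers that are hard to separate.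
 - Fallback by known chemistry: it sets out from 17 and rejoins the route at 25.
   - MnO2 in CH2Cl2 oxidises the benzylic alcohol to the salicylaldehyde F1.
   - Heating with 2-methylprop-1-enylboronic acid and dibenzylamine in dioxane gives the 2,2-dimethyl-2H-chromene F2. The sequence is a Petasis-type condensation, loss of the amine and oxa-6π electrocyclisation.
   - Jacobsen–Katsuki epoxidation gives the (3'S,4'S)-epoxide F3. The catalyst is the (S,S)-N,N'-bis(3,5-di-tert-butylsalicylidene)cyclohexane-1,2-diamine manganese chloride complex (trivalent manganese), with NaOCl and 4-phenylpyridine N-oxide in CH2Cl2 at 0 °C. This antipode is known to deliver (3S,4S)-epoxides from 2,2-dimethylchromenes.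
   - H2 over Pd/C then cleaves the benzylic C4'–O bond and both benzyl ethers in one operation. The C3'–O bond stays intact.

2. Step 14.
 - What may go wrong:
   - Fragmentation of the pentacoordinate siliconate with expulsion of the aryloxide, since the C–Si bond can lie anti-periplanar to C2'–O1'. This opens the pyran ring faster than carbon migrates to oxygen.
   - Perhydrolysis of the lactone or ester.
 - Fallback: it sets out from 23 and rejoins the route at 25.
   - The fragmentation is driven to completion on purpose with TBAF in THF at 0 °C, which gives the ortho-prenylphenol F4.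
   - DDQ in refluxing toluene effects the classical cyclodehydrogenation of F4 to the 2,2-dimethyl-2H-chromene F2.
   - F2 is carried through the (3'S,4'S)-epoxide F3 and the global hydrogenolysis described under step 13, so C3' is set afresh by the epoxidation catalyst.

3. Step 10.
 - What may go wrong:
   - Insufficient facial discrimination of the furanolate by the ammonium ion.
   - Competing attack through C3 or through oxygen of the ambident anion.
   - Autoxidation of the anion.
   - Decay of the labile bromide before it is consumed.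
 - A partial enrichment should be upgradable by crystallisation of 16 or 17.
 - Fallback: it sets out from 9 (with 15) and rejoins the route at 16.
   - The dianion of 9 (LiHMDS, 2.1 equiv, THF, −78 °C) carries its carbanionic charge at C5 only and is benzylated with 15 to the racemic C5-benzyl isotetronic acid F5.
   - TMSCHN2 converts F5 into the racemic methyl ether F6.
   - Preparative chromatography on a polysaccharide-carbamate chiral stationary phase separates 16 from the (R)-enantiomer F7.

**Further compounds**
F1 | step 13 | methyl (2S)-3-[3,4-bis(benzyloxy)phenyl]-2-(3-formyl-4-hydroxybenzyl)-4-methoxy-5-oxo-2,5-dihydrofuran-2-carboxylate | COC(=O)[C@@]1(Cc2ccc(O)c(C=O)c2)OC(=O)C(OC)=C1c1ccc(OCc2ccccc2)c(OCc2ccccc2)c1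
F2 | step 13 | methyl (2S)-3-[3,4-bis(benzyloxy)phenyl]-2-[(2,2-dimethyl-2H-chromen-6-yl)methyl]-4-methoxy-5-oxo-2,5-dihydrofuran-2-carboxylate | COC(=O)[C@@]1(Cc2ccc3c(c2)C=CC(C)(C)O3)OC(=O)C(OC)=C1c1ccc(OCc2ccccc2)c(OCc2ccccc2)c1
F3 | step 13 | methyl (2S)-3-[3,4-bis(benzyloxy)phenyl]-2-{[(3S,4S)-3,4-epoxy-2,2-dimethyl-3,4-dihydro-2H-chromen-6-yl]methyl}-4-methoxy-5-oxo-2,5-dihydrofuran-2-carboxylate | COC(=O)[C@@]1(Cc2ccc3c(c2)[C@@H]4O[C@@H]4C(C)(C)O3)OC(=O)C(OC)=C1c1ccc(OCc2ccccc2)c(OCc2ccccc2)c1
F4 | step 14 | methyl (2S)-3-[3,4-bis(benzyloxy)phenyl]-2-[4-hydroxy-3-(3-methylbut-2-enyl)benzyl]-4-methoxy-5-oxo-2,5-dihydrofuran-2-carboxylate | COC(=O)[C@@]1(Cc2ccc(O)c(CC=C(C)C)c2)OC(=O)C(OC)=C1c1ccc(OCc2ccccc2)c(OCc2ccccc2)c1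
F5 | step 10 | methyl (±)-3-[3,4-bis(benzyloxy)phenyl]-2-[(2,2-dimethyl-4H-1,3-benzodioxin-6-yl)methyl]-4-hydroxy-5-oxo-2,5-dihydrofuran-2-carboxylate | COC(=O)C1(Cc2ccc3OC(C)(C)OCc3c2)OC(=O)C(O)=C1c1ccc(OCc2ccccc2)c(OCc2ccccc2)c1
F6 | step 10 | methyl (±)-3-[3,4-bis(benzyloxy)phenyl]-2-[(2,2-dimethyl-4H-1,3-benzodioxin-6-yl)methyl]-4-methoxy-5-oxo-2,5-dihydrofuran-2-carboxylate | COC(=O)C1(Cc2ccc3OC(C)(C)OCc3c2)OC(=O)C(OC)=C1c1ccc(OCc2ccccc2)c(OCc2ccccc2)c1
F7 | step 10 | methyl (2R)-3-[3,4-bis(benzyloxy)phenyl]-2-[(2,2-dimethyl-4H-1,3-benzodioxin-6-yl)methyl]-4-methoxy-5-oxo-2,5-dihydrofuran-2-carboxylate | COC(=O)[C@]1(Cc2ccc3OC(C)(C)OCc3c2)OC(=O)C(OC)=C1c1ccc(OCc2ccccc2)c(OCc2ccccc2)c1
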